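**Plan**

Numbering used: chromene O1, C2 (CMe2), C3, C4, C4a, C5 (OH), C6, C7 (arylethyl), C8 (prenyl), C8a; ring A is the benzo ring, ring B the 4-hydroxyphenyl ring.
Retrosynthesis cuts, in order: (a) the two phenol MOM groups; (b) a helper formyl group on C3; (c) the pyran ring at C3=C4 and O1–C2, leaving a 3-prenylsalicylaldehyde and 3-methylbut-2-enal; (d) the C8 side chain (prenyl from allyl by cross-metathesis, allyl delivered from O1 by Claisen rearrangement); (e) the formyl carbon on C4a (metalation between the two ring-A oxygens of dihydroresveratrol).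
Forward: the bibenzyl chain is bought intact; ring A is formylated between its oxygens, one oxygen is freed, allylated and used to carry the side chain to C8; only then is the one new ring, the pyran ring, closed, the helper removed and the phenols unmasked.
Enabling feature: O1 (on C8a) and C4 (on C4a) sit on neighbouring carbons of ring A, so the pyran ring is a masked salicylaldehyde. C2 and C3 map onto the electrophilic β-carbon (already bearing both methyls) and the nucleophilic α-carbon of an enal. C2 has no hydrogen, so C3=C4 cannot move.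
Stereochemistry: the target has no stereocentre; C3=C4 is cis by the ring and the prenyl double bond carries two identical methyl groups.

Key step: step 7

Remark: dihydroresveratrol is taken as a purchasable starting material; all other reagents are common catalogue chemicals.

**Step 1**
Reactants: 1 dihydroresveratrol (5-[2-(4-hydroxyphenyl)ethyl]benzene-1,3-diol); 2 chloromethyl methyl ether
Product: 3 1,3-bis(methoxymethoxy)-5-{2-[4-(methoxymethoxy)phenyl]ethyl}benzene
Conditions: MOMCl, i-Pr2NEt, CH2Cl2, 0 °C to rt
Reagents that add atoms: chloromethyl methyl ether (MOMCl), COCCl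
Why: Base-mediated O-alkylation of the three phenols (MOM acetal protection), which also places on ring A the two OMOM groups that direct the metalation of step 2.

**Step 2**
Reactants: 3 tris-MOM ether of dihydroresveratrol; 4 N,N-dimethylformamide
Product: 7 2,6-bis(methoxymethoxy)-4-{2-[4-(methoxymethoxy)phenyl]ethyl}benzaldehyde, via aryllithium 5 (not isolated), via lithium hemiaminolate 6 (not isolated)
Conditions: n-BuLi, THF, 0 °C; DMF, 0 °C to rt; H2O
Reagents that add atoms: N,N-dimethylformamide (DMF), CN(C)C=O
Why: Directed ortho-metalation then formylation: the ring-A carbon between the two OMOM groups is the most acidic aryl C–H because both acetal oxygens hold the lithium, so n-BuLi should metalate there and not beside the single OMOM group of ring B, and the aryllithium adds to DMF to give the aldehyde on aqueous work-up.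

**Step 3**
Reactants: 7 tris-MOM aldehyde
Product: 8 2-hydroxy-6-(methoxymethoxy)-4-{2-[4-(methoxymethoxy)phenyl]ethyl}benzaldehyde
Conditions: 3 M aq. HCl, THF, rt, stopped at mono-cleavage
Reagents that add atoms: none
Why: Acid hydrolysis of a MOM acetal under kinetic control: the MOM ether ortho to the formyl group leaves fastest (the salicylaldehyde-type phenol is the better leaving group), the freed phenol then binds the formyl oxygen in a hydrogen bond that slows loss of the second ortho MOM group, and the ring-B MOM ether lacks this assistance.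

**Step 4**
Reactants: 8 mono-phenol aldehyde; 9 allyl bromide
Product: 10 2-(methoxymethoxy)-4-{2-[4-(methoxymethoxy)phenyl]ethyl}-6-(prop-2-en-1-yloxy)benzaldehyde
Conditions: K2CO3, DMF, 50 °C
Reagents that add atoms: allyl bromide, C=CCBr
Why: Williamson ether synthesis on the only free phenol, whose hydrogen bond to the formyl group is broken by K2CO3 in DMF.

**Step 5**
Reactants: 10 allyl ether
Product: 12 2-hydroxy-6-(methoxymethoxy)-4-{2-[4-(methoxymethoxy)phenyl]ethyl}-3-(prop-2-en-1-yl)benzaldehyde, via dienone 11 (not isolated)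
Conditions: N,N-diethylaniline, 190 °C
Reagents that add atoms: none
Why: Aromatic Claisen rearrangement ([3,3]-sigmatropic shift): of the two carbons ortho to the allyloxy group only the future C8 carries hydrogen (the other bears the formyl group), so the allyl group should migrate there, and tautomerisation of the dienone restores ring A and frees O1–H next to the formyl group.

**Step 6**
Reactants: 12 3-allylsalicylaldehyde; 13 2-methylbut-2-ene
Product: 14 2-hydroxy-6-(methoxymethoxy)-4-{2-[4-(methoxymethoxy)phenyl]ethyl}-3-(3-methylbut-2-en-1-yl)benzaldehyde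
Conditions: second-generation Grubbs catalyst RuCl2(=CHPh)(PCy3)(H2IMes) (5 mol %), 2-methylbut-2-ene (excess), CH2Cl2, rt
Reagents that add atoms: 2-methylbut-2-ene, CC=C(C)C
Why: Olefin cross-metathesis of the terminal allyl group with excess 2-methylbut-2-ene, which exchanges the =CH2 terminus for =C(CH3)2 and releases propene; the free phenol and the aldehyde are tolerated by the ruthenium alkylidene.

**Step 7**
Reactants: 14 3-prenylsalicylaldehyde; 15 3-methylbut-2-enal
Product: 18 5-(methoxymethoxy)-7-{2-[4-(methoxymethoxy)phenyl]ethyl}-2,2-dimethyl-8-(3-methylbut-2-en-1-yl)-2H-chromene-3-carbaldehyde, via oxa-Michael adduct 16 (not isolated), via aldol 17 (not isolated)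
Conditions: K2CO3, 3-methylbut-2-enal (3 equiv), 1,4-dioxane, 100 °C
Reagents that add atoms: 3-methylbut-2-enal (prenal), CC(C)=CC=O
Why: K2CO3 deprotonates the single free phenol (O1–H) of 14, the phenoxide adds in conjugate (oxa-Michael) fashion to the β-carbon of the enal to make O1–C2 and an aldehyde enolate (16), whose α-carbon attacks the neighbouring ring-A formyl carbon in an intramolecular aldol addition that closes the pyran ring by making the C3–C4 bond (17), and E1cB loss of water turns this bond into the C3=C4 double bond of 18. The closest known reaction type is the base-mediated domino oxa-Michael/aldol condensation of salicylaldehydes with α,β-unsaturated aldehydes (3-methylbut-2-enal included) to 2H-chromene-3-carbaldehydes. The one ring formed, the six-membered pyran ring, closes in a 6-(enolexo)-exo-trig aldol mode. No stereocentre remains: C2 carries two methyl groups, the two stereocentres of aldol 17 are erased by the dehydration, and the ring fixes the cis geometry of C3=C4. The step needs conjugate addition through oxygen to win over 1,2-addition and over γ-aldol condensation of the enal dienolate, and it needs the crowded O1 (flanked by the prenyl group and the formyl carbon) to add to a β,β-disubstituted enal. The substrate secures this because O1 is the only free nucleophile (O5 and the ring-B oxygen are MOM-capped), the formyl carbon sits ortho to O1 so each reversible Michael adduct is trapped by a fast six-ring aldol, and the irreversible dehydration to the arene-conjugated enal drains all equilibria toward 18.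

**Step 8**
Reactants: 18 chromene-3-carbaldehyde
Product: 19 5-(methoxymethoxy)-7-{2-[4-(methoxymethoxy)phenyl]ethyl}-2,2-dimethyl-8-(3-methylbut-2-en-1-yl)-2H-chromene
Conditions: RhCl(PPh3)3 (1.1 equiv), PhCN, 130 °C
Reagents that add atoms: none
Why: Tsuji–Wilkinson decarbonylation: oxidative addition of the formyl C–H bond to monovalent rhodium, extrusion of CO onto the metal and C–H reductive elimination replace the helper formyl group on C3 by hydrogen, and because C2 is quaternary the C3=C4 double bond cannot migrate.

**Step 9**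
Reactants: 19 bis-MOM chromene
Product: 20 7-[2-(4-hydroxyphenyl)ethyl]-2,2-dimethyl-8-(3-methylbut-2-en-1-yl)-2H-chromen-5-ol (target)
Conditions: HCl (1.25 M in MeOH), rt to 40 °C
Reagents that add atoms: none
Why: Acid-catalysed transacetalisation of both aryl MOM ethers to methanol under mild conditions; the prenyl group has no free hydroxyl on a neighbouring ring carbon (its neighbours are C7 and the ether carbon C8a), so acid-induced chroman formation is not possible.

**Compound list**

1 | dihydroresveratrol, 5-[2-(4-hydroxyphenyl)ethyl]benzene-1,3-diol | Oc1ccc(CCc2cc(O)cc(O)c2)cc1 | starting material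
2 | chloromethyl methyl ether (MOMCl) | COCCl | starting material
3 | 1,3-bis(methoxymethoxy)-5-{2-[4-(methoxymethoxy)phenyl]ethyl}benzene | COCOc1ccc(CCc2cc(OCOC)cc(OCOC)c2)cc1 | intermediate
4 | N,N-dimethylformamide | CN(C)C=O | starting material
5 | {2,6-bis(methoxymethoxy)-4-{2-[4-(methoxymethoxy)phenyl]ethyl}phenyl}lithium (not isolated) | COCOc1ccc(CCc2cc(OCOC)c([Li])c(OCOC)c2)cc1 | intermediate
6 | lithium (dimethylamino){2,6-bis(methoxymethoxy)-4-{2-[4-(methoxymethoxy)phenyl]ethyl}phenyl}methanolate, racemic (not isolated) | COCOc1ccc(CCc2cc(OCOC)c(C(O[Li])N(C)C)c(OCOC)c2)cc1 | intermediate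
7 | 2,6-bis(methoxymethoxy)-4-{2-[4-(methoxymethoxy)phenyl]ethyl}benzaldehyde | COCOc1ccc(CCc2cc(OCOC)c(C=O)c(OCOC)c2)cc1 | intermediate
8 | 2-hydroxy-6-(methoxymethoxy)-4-{2-[4-(methoxymethoxy)phenyl]ethyl}benzaldehyde | COCOc1ccc(CCc2cc(O)c(C=O)c(OCOC)c2)cc1 | intermediate
9 | allyl bromide (3-bromoprop-1-ene) | C=CCBr | starting material
10 | 2-(methoxymethoxy)-4-{2-[4-(methoxymethoxy)phenyl]ethyl}-6-(prop-2-en-1-yloxy)benzaldehyde | C=CCOc1cc(CCc2ccc(OCOC)cc2)cc(OCOC)c1C=O | intermediate
11 | 2-(methoxymethoxy)-4-{2-[4-(methoxymethoxy)phenyl]ethyl}-6-oxo-5-(prop-2-en-1-yl)cyclohexa-1,3-diene-1-carbaldehyde, racemic (not isolated) | O=C1C(CC=C)C(CCc2ccc(OCOC)cc2)=CC(OCOC)=C1C=O | intermediate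
12 | 2-hydroxy-6-(methoxymethoxy)-4-{2-[4-(methoxymethoxy)phenyl]ethyl}-3-(prop-2-en-1-yl)benzaldehyde | C=CCc1c(O)c(C=O)c(OCOC)cc1CCc1ccc(OCOC)cc1 | intermediate
13 | 2-methylbut-2-ene | CC=C(C)C | starting material
14 | 2-hydroxy-6-(methoxymethoxy)-4-{2-[4-(methoxymethoxy)phenyl]ethyl}-3-(3-methylbut-2-en-1-yl)benzaldehyde | CC(C)=CCc1c(O)c(C=O)c(OCOC)cc1CCc1ccc(OCOC)cc1 | intermediate
15 | 3-methylbut-2-enal (prenal) | CC(C)=CC=O | starting material
16 | 6-(methoxymethoxy)-4-{2-[4-(methoxymethoxy)phenyl]ethyl}-3-(3-methylbut-2-en-1-yl)-2-[(2-methyl-4-oxobutan-2-yl)oxy]benzaldehyde (not isolated) | CC(C)=CCc1c(CCc2ccc(OCOC)cc2)cc(OCOC)c(C=O)c1OC(C)(C)CC=O | intermediate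
17 | 4-hydroxy-5-(methoxymethoxy)-7-{2-[4-(methoxymethoxy)phenyl]ethyl}-2,2-dimethyl-8-(3-methylbut-2-en-1-yl)-3,4-dihydro-2H-chromene-3-carbaldehyde, diastereomer mixture with C3 and C4 undefined (not isolated) | CC(C)=CCc1c(CCc2ccc(OCOC)cc2)cc(OCOC)c2c1OC(C)(C)C(C=O)C2O | intermediate
18 | 5-(methoxymethoxy)-7-{2-[4-(methoxymethoxy)phenyl]ethyl}-2,2-dimethyl-8-(3-methylbut-2-en-1-yl)-2H-chromene-3-carbaldehyde | CC(C)=CCc1c(CCc2ccc(OCOC)cc2)cc(OCOC)c2c1OC(C)(C)C(C=O)=C2 | intermediate
19 | 5-(methoxymethoxy)-7-{2-[4-(methoxymethoxy)phenyl]ethyl}-2,2-dimethyl-8-(3-methylbut-2-en-1-yl)-2H-chromene | CC(C)=CCc1c(CCc2ccc(OCOC)cc2)cc(OCOC)c2c1OC(C)(C)C=C2 | intermediate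
20 | 7-[2-(4-hydroxyphenyl)ethyl]-2,2-dimethyl-8-(3-methylbut-2-en-1-yl)-2H-chromen-5-ol | CC(C)=CCc1c(CCc2ccc(O)cc2)cc(O)c2c1OC(C)(C)C=C2 | target

**Count**

Total step count: 9. Longest linear sequence: 9 steps (1 to 20).

**Steps most likely to fail**

1. Step 7 (domino oxa-Michael/aldol condensation). The crowded phenoxide may add too slowly to the β,β-disubstituted enal, so that self-condensation of the enal or γ-aldol condensation of its dienolate with the formyl group takes over. The fallback closes the same bond by olefin metathesis and needs no formyl helper. It sets out from 14. O-alkylation with 3-chloro-3-methylbut-1-yne (K2CO3, KI, CuI, DMF, 60 °C) should give the aryl 1,1-dimethylpropargyl ether F1. Semihydrogenation (H2, Pd/CaCO3 poisoned with Pb(OAc)2, quinoline, EtOAc, rt) should give the aryl 1,1-dimethylallyl ether F2. Wittig methylenation (Ph3PCH3Br, KOtBu, THF, 0 °C) should give the styrene F3. Ring-closing metathesis (second-generation Grubbs catalyst RuCl2(=CHPh)(PCy3)(H2IMes), CH2Cl2, 40 °C) should then form C3=C4 and come back to the route at 19, so step 8 is not needed.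

2. Step 8 (decarbonylation). CO extrusion from the hindered, conjugated formyl group may be slow, and rhodium hydride species formed at 130 °C may shift the prenyl double bond into conjugation with ring A. The fallback replaces decarbonylation by oxidation and decarboxylation. It sets out from 18. Pinnick oxidation (NaClO2, NaH2PO4, 2-methylbut-2-ene, t-BuOH/H2O, rt) should give the chromene-3-carboxylic acid F4. Copper-mediated protodecarboxylation of this cinnamic-type acid (Cu2O, 1,10-phenanthroline, NMP/quinoline, 170 °C) should come back to the route at 19.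

3. Step 3 (removal of one MOM group). Over-hydrolysis may occur, with loss of the second ortho MOM group or of the ring-B MOM group, or the reaction may stall and leave mixtures. The fallback uses exhaustive cleavage followed by chelation-controlled re-protection. It sets out from 7. HCl in MeOH at 50 °C should remove all three MOM groups and give 2,6-dihydroxy-4-[2-(4-hydroxyphenyl)ethyl]benzaldehyde F5. MOMCl (2.1 equiv) and i-Pr2NEt in CH2Cl2 at 0 °C should then cap the ring-B phenol and one ring-A phenol, while the last hydroxyl stays locked in its hydrogen bond to the formyl oxygen; this comes back to the route at 8.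

**Further compounds**

F1 | step 7 | 6-(methoxymethoxy)-4-{2-[4-(methoxymethoxy)phenyl]ethyl}-3-(3-methylbut-2-en-1-yl)-2-[(2-methylbut-3-yn-2-yl)oxy]benzaldehyde | CC(C)=CCc1c(CCc2ccc(OCOC)cc2)cc(OCOC)c(C=O)c1OC(C)(C)C#C
F2 | step 7 | 6-(methoxymethoxy)-4-{2-[4-(methoxymethoxy)phenyl]ethyl}-3-(3-methylbut-2-en-1-yl)-2-[(2-methylbut-3-en-2-yl)oxy]benzaldehyde | CC(C)=CCc1c(CCc2ccc(OCOC)cc2)cc(OCOC)c(C=O)c1OC(C)(C)C=C
F3 | step 7 | 2-ethenyl-1-(methoxymethoxy)-5-{2-[4-(methoxymethoxy)phenyl]ethyl}-4-(3-methylbut-2-en-1-yl)-3-[(2-methylbut-3-en-2-yl)oxy]benzene | CC(C)=CCc1c(CCc2ccc(OCOC)cc2)cc(OCOC)c(C=C)c1OC(C)(C)C=C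
F4 | step 8 | 5-(methoxymethoxy)-7-{2-[4-(methoxymethoxy)phenyl]ethyl}-2,2-dimethyl-8-(3-methylbut-2-en-1-yl)-2H-chromene-3-carboxylic acid | CC(C)=CCc1c(CCc2ccc(OCOC)cc2)cc(OCOC)c2c1OC(C)(C)C(C(=O)O)=C2
F5 | step 3 | 2,6-dihydroxy-4-[2-(4-hydroxyphenyl)ethyl]benzaldehyde | O=Cc1c(O)cc(CCc2ccc(O)cc2)cc1O
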